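(The readings were generated by integration with made-up constants, noise included.)

Target in the eta run arrives late: at 2.50 min substrate reads 0 % while target reads 54.5 %, and the last three readings of that run average 74.2 %.

| flask | substrate | capture agent | remark | time |
|---|---|---|---|---|
| eta | 0.50 M | 10 mM | run made earlier |  |
| delta | 0.50 M | 5 mM | run made earlier |  |
| theta | 0.50 M | 20 mM | run made earlier |  |
| spring | 0.50 M | 10.0 mM | a closed flask charged with all of it at once and left for 20 min | 20 min |
| summer | 0.50 M (fed, over 20.0 min) | 10.0 mM | a stirred flask in which substrate is dosed at a steady rate over 20.0 min without added volume, worked up at 20 min | 20 min |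
| winter | 0.50 M | 10.0 mM | a single well-mixed tank run continuously and read at steady state, 20 min in it on average |  |

- eta (time / min: target / %, substrate / %): 0.833: 22.0, 4.4; 2.50: 54.5, 0; 4.00: 69.5, 0; 6.00: 73.1, 0.1; 10.0: 75.3, 0; 12.0: 74.1, 0
- delta (time / min: target / %, substrate / %): 1.50: 40.6, 0; 2.50: 56.4, 0.4; 4.00: 68.6, 0.5; 8.00: 74.3, 0.7; 12.0: 76.2, 0; 20.0: 77.1, 0.6
- theta (time / min: target / %, substrate / %): 3.00: 59.6, 0.1; 6.00: 72.1, 0.3; 10.0: 72.4, 1.4; 12.0: 71.0, 0.3; 15.0: 72.7, 0; 20.0: 73.8, 0.2

(readings scatter by 1 percentage point)

- the set-up with the highest amount of target at the outlet or at the end, in percent of the substrate put in ("none" if the first two lie within 2 percentage points) (spring / summer / winter / none)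
- amount of target at the outlet or at the end, in percent of the substrate put in, spring
- amount of target at the outlet or at the end, in percent of the substrate put in, summer
- amount of target at the outlet or at the end, in percent of the substrate put in, winter

- the stated concentrations are those of everything mixed, before any reaction; amounts are the same in each set-up
- the feed brings no volume worth counting
- the earlier runs were made in a closed, stirred flask

Where does spring stop? Its charge is that of the eta run, so the reckoning here takes the eta plateau of 74.2 % for spring, and with the capture agent charged at 2.00 % of the substrate in every set-up, it carries the same plateau to summer and winter.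

How late does target come? Read as a first-order rise towards that plateau, the eta reading at 2.50 min gives a rate of 0.531 /min, whose inverse is the lag of target, 1.88 min. That is shorter than the 20 min of spring, so spring has time to reach its plateau.

What does the lag cost when substrate arrives late? The lag share, the lag divided by the dosing time, 9.42 %, is taken here as the fraction of a steady feed not yet turned into target when the feed ends, so the reckoning puts summer at 67.2 %. For the winter tank, with 20 min on average, the reckoning holds back the fraction lag/(lag + time) and puts the outlet at 67.8 %. The reckoning therefore sets spring ahead of winter by 6.4 percentage points, which is more than the margin of 2 points, and spring is the reckoned choice.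

The forecast, holding that “a hidden intermediate sits between them”, named spring with 75.5 %, 68 % and 69 % for spring, summer and winter, which are its own figures and not those reckoned here.

The flask gives spring as best, with 74.1 % in spring, 67.3 % in summer and 68.0 % in winter.

    substrate → open intermediate (k = 3.80 /min)
    open intermediate ⇌ target (K = 3.10, k = 0.490 /min)
    open intermediate + capture agent → trapped intermediate (k = 6.40 /M/min)

Spring stops at 74.1 % mainly because target falls back to open intermediate, for spring with that step made one-way gives 98.0 %. Summer ends 6.8 points below spring, and the slow dosing is part of the reason: summer without it gives 74.1 % against 67.3 %, and the lag share of the spring target comes to 7 points. The same summer flask read at 80 min, some 31.9 lags after the feed ends, holds 74.1 % of target.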